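**Plan**
- Cuts: the bond from the methylene bridge to trione ring C (o-quinone methide/Michael union of a chromene half and a chiral trione half); in the chromene half the C8–acyl bond, then together O1–C8a and C2–C3 of pyran ring B, back to an acetone adduct on the carbon between the two bromines of 4,6-dibromoresorcinol diallyl ether; in the trione half the two ring C–C bonds made from a geranyl(methyl)malonate and pentane-2,4-dione.
- Enabling feature: O1 sits on C8a, between the acyl-bearing C8 and the styrene-bearing C4a of resorcinol ring A. A CMe2OH group on C8a can pass its oxygen to C8a by a 1,2-aryl shift; the ArO–CMe2 cation then lies next to vinyl carbon C3, and its attack leaves a C4 cation stabilised by the oxygens at C5, C7 and O1.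
- Forward: ring A is bought; ring B arises in step 5; hexanoyl enters at C8 by Br/Li exchange; deallylation and a Mannich reaction arm C6; ring C is closed by dianion acylation and Claisen condensation; the halves are joined last.
- Stereochemistry: the one stereocentre (4R, quaternary) comes from esterase desymmetrisation of the prochiral malonate and is carried unchanged; the E alkene comes from geranyl bromide.

Key step: step 5

Assumption: the esterase is taken to cleave the pro-S ester group of 25; if it prefers the other, the same half ester series is used with the carboxyl roles exchanged (the ester acylates the dianion, the acid is activated for ring closure).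

Step 1
Reactants: 1 4,6-dibromobenzene-1,3-diol; 2 3-bromoprop-1-ene (allyl bromide)
Product: 3 1,5-dibromo-2,4-bis(prop-2-en-1-yloxy)benzene
Conditions: 2 (2.5 equiv), K2CO3 (3 equiv), MeCN, 60 °C
Reagents that add atoms: allyl bromide 2, C=CCBr
Why: Williamson ether synthesis on both phenols; the allyl ethers should survive the organolithium and hypervalent-iodine steps and leave later under neutral conditions.

Step 2
Reactants: 3 1,5-dibromo-2,4-bis(prop-2-en-1-yloxy)benzene; 4 propan-2-one (acetone)
Product: 6 2-[2,6-dibromo-3,5-bis(prop-2-en-1-yloxy)phenyl]propan-2-ol, via aryllithium 5 (not isolated)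
Conditions: LiN(iPr)2 (1.1 equiv), THF, −78 °C; then 4 (3 equiv), −78 → 0 °C; then H2O
Reagents that add atoms: acetone 4, CC(C)=O
Why: Amide-base metalation should take the most acidic ring hydrogen, the one flanked by two bromines, and the 2,6-dibromoaryllithium (stable at −78 °C) adds 1,2 to the ketone; by the symmetry of 3 the carbinol carbon (future C8a) lands between the future C8 and C4a without a regiochemical choice.

Step 3
Reactants: 6 2-[2,6-dibromo-3,5-bis(prop-2-en-1-yloxy)phenyl]propan-2-ol; 7 N,N-dimethylformamide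
Product: 9 4-bromo-3,3-dimethyl-5,7-bis(prop-2-en-1-yloxy)-1,3-dihydro-2-benzofuran-1-ol (lactol; racemic at the lactol carbon), via dilithio species 8 (not isolated)
Conditions: n-BuLi (2.1 equiv), THF, −78 °C; then 7 (3 equiv), −78 → 0 °C; then H2O
Reagents that add atoms: N,N-dimethylformamide 7, CN(C)C=O
Why: After deprotonation of the hydroxyl, one bromine–lithium exchange (the bromines are equivalent and a second exchange on the dianion is disfavoured) and formylation give the hydroxy aldehyde, which should close to the five-membered lactol.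

Step 4
Reactants: 9 the lactol; 10 methyltriphenylphosphonium bromide
Product: 12 2-[2-bromo-6-ethenyl-3,5-bis(prop-2-en-1-yloxy)phenyl]propan-2-ol, via open-chain aldehyde 11 (not isolated)
Conditions: 10 (3 equiv), KOtBu (3 equiv), THF, 0 → 25 °C
Reagents that add atoms: methyltriphenylphosphonium bromide 10, C[P+](c1ccccc1)(c1ccccc1)c1ccccc1.[Br-]
Why: Wittig methylenation of a lactol through its ring-opened aldehyde form; the basic medium keeps the acid-sensitive tertiary benzylic alcohol next to the styrene intact.

Step 5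
Reactants: 12 2-[2-bromo-6-ethenyl-3,5-bis(prop-2-en-1-yloxy)phenyl]propan-2-ol
Product: 16 8-bromo-2,2-dimethyl-5,7-bis(prop-2-en-1-yloxy)-2H-chromene, via alkoxyiodonium triflate 13 (not isolated), via aryloxocarbenium triflate 14 (not isolated), via chroman-4-yl cation 15 (not isolated)
Conditions: PhI(OAc)2 (1.05 equiv), Me3SiOTf (2.1 equiv), pyridine (2.1 equiv), CH2Cl2, 25 °C, to form [PhI(pyridine)2](OTf)2 in the flask; then 12, 4 Å molecular sieves, −40 → 0 °C, dark
Reagents that add atoms: none
Why: Proposed new method: the tertiary hydroxyl of 12 exchanges onto the trivalent iodine centre to give alkoxyiodonium salt 13, whose O–I bond breaks with loss of iodobenzene while aryl carbon C8a shifts from C2 to oxygen (a Hock/Criegee-type 1,2-aryl shift from carbon to oxygen), which makes the O1–C8a bond and aryloxocarbenium ion 14; the vinyl terminus C3 then adds to C2 (Prins-type closure) to give the C4 cation 15, and loss of the C3 proton to pyridine gives the 2H-chromene. The closest known reaction types are the oxidative rearrangement of benzylic tertiary alcohols by N-ligated dicationic phenyliodine reagents, in which the oxocarbenium ion is caught by an external nucleophile, and the Prins cyclisation; an ortho vinyl group as the internal trap has not been shown. Ring B closes in the 6-endo-trig mode, equally a cationic oxa-6π closure of the 2-oxonia-triene C2=O1–C8a=C4a–C4=C3, and attack at C4 is excluded because it would leave a primary cation. No stereocentre is formed. The step needs O–I heterolysis with aryl shift to outrun both ionisation of the C2–O bond (after which the vinyl group would close onto C2 from carbon) and attack of the styrene on iodine; this is secured by the buffered medium free of strong Brønsted acid, by the fast ligand exchange of alcohols at cationic iodine, by the relief of strain when the CMe2 group wedged between Br and vinyl leaves C8a, and by the oxygens at C5, C7 and the new O1, all ortho or para to C4a, which stabilise cation 15. The position of the ring oxygen relative to the future acyl carbon needs no control, because O1 can only enter at the carbon that carried the carbinol.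

Step 6
Reactants: 16 8-bromo-2,2-dimethyl-5,7-bis(prop-2-en-1-yloxy)-2H-chromene; 17 N-methoxy-N-methylhexanamide
Product: 19 1-[2,2-dimethyl-5,7-bis(prop-2-en-1-yloxy)-2H-chromen-8-yl]hexan-1-one, via 8-lithiochromene 18 (not isolated)
Conditions: n-BuLi (1.05 equiv), THF, −78 °C; then 17 (1.2 equiv), −78 → 0 °C; then H2O
Reagents that add atoms: N-methoxy-N-methylhexanamide 17, CCCCCC(=O)N(C)OC
Why: Bromine–lithium exchange and acylation by an N-methoxy-N-methylamide, whose chelated tetrahedral adduct stops at the ketone; the bromine carried from step 2 places the hexanoyl group on C8 with no competition from C6.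

Step 7
Reactants: 19 1-[2,2-dimethyl-5,7-bis(prop-2-en-1-yloxy)-2H-chromen-8-yl]hexan-1-one
Product: 20 1-(5,7-dihydroxy-2,2-dimethyl-2H-chromen-8-yl)hexan-1-one
Conditions: Pd(PPh3)4 (5 mol %), morpholine (10 equiv), THF, 25 °C
Reagents that add atoms: none
Why: Zerovalent-palladium-catalysed deallylation (Tsuji–Trost-type allyl transfer to the amine) should free both phenols under neutral conditions that spare the chromene alkene and the ketone.

Step 8
Reactants: 20 1-(5,7-dihydroxy-2,2-dimethyl-2H-chromen-8-yl)hexan-1-one; 21 N,N-dimethylmethyleneiminium iodide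
Product: 22 1-{6-[(dimethylamino)methyl]-5,7-dihydroxy-2,2-dimethyl-2H-chromen-8-yl}hexan-1-one
Conditions: 21 (1.05 equiv), K2CO3 (1.5 equiv), CH2Cl2, 0 → 25 °C
Reagents that add atoms: N,N-dimethylmethyleneiminium iodide 21, C=[N+](C)C.[I-]
Why: Mannich aminomethylation at C6, the only free position of ring A and the one flanked by two phenolic hydroxyls.

Step 9
Reactants: 23 dimethyl 2-methylpropanedioate; 24 (2E)-1-bromo-3,7-dimethylocta-2,6-diene (geranyl bromide)
Product: 25 dimethyl 2-[(2E)-3,7-dimethylocta-2,6-dien-1-yl]-2-methylpropanedioate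
Conditions: NaH (1.1 equiv), THF, 0 °C; then 24 (1.05 equiv), 0 → 25 °C
Reagents that add atoms: geranyl bromide 24, BrC/C=C(\C)CCC=C(C)C
Why: SN2 alkylation of the malonate enolate at the primary allylic carbon with retention of the E alkene, giving a prochiral quaternary diester.

Step 10
Reactants: 25 dimethyl 2-[(2E)-3,7-dimethylocta-2,6-dien-1-yl]-2-methylpropanedioate
Product: 26 (2R)-2-[(2E)-3,7-dimethylocta-2,6-dien-1-yl]-3-methoxy-2-methyl-3-oxopropanoic acid
Conditions: pig liver esterase (a carboxylesterase), 0.1 M phosphate buffer pH 7.5/DMSO 9:1, 25 °C; product extracted at pH 3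
Reagents that add atoms: water, O
Why: Enzymatic desymmetrisation of a prochiral α,α-disubstituted malonate diester, in which the esterase hydrolyses one of the two enantiotopic ester groups and its active site sets the quaternary centre as R.

Step 11
Reactants: 26 the (2R)-half ester; 27 pentane-2,4-dione
Product: 30 (4R)-2-acetyl-4-[(2E)-3,7-dimethylocta-2,6-dien-1-yl]-3,5-dihydroxy-4-methylcyclohexa-2,5-dien-1-one, via acyl imidazolide 28 (not isolated), via triketo ester 29 (not isolated)
Conditions: 1,1'-carbonyldiimidazole (1.1 equiv), THF, 25 °C; then added to the dianion made from 27 (3 equiv) and LiN(iPr)2 (6 equiv), THF, −78 → 0 °C, then 40 °C; then aq. HCl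
Reagents that add atoms: pentane-2,4-dione 27, CC(=O)CC(C)=O
Why: The β-diketone dianion is acylated at its terminal carbon by the acyl imidazolide (far more electrophilic than the hindered methyl ester, so the acid carbon becomes the ring carbonyl next to the unsubstituted ring carbon), and Claisen (Dieckmann-type) closure of the central carbon onto the methyl ester, the only six-membered mode, follows; this assignment of the two carboxyl carbons turns the configuration of 26 into 4R, and the quaternary centre itself is not touched.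

Step 12
Reactants: 22 the Mannich base; 30 the (4R)-trione
Product: 32 (4R)-2-acetyl-4-[(2E)-3,7-dimethylocta-2,6-dien-1-yl]-6-[(8-hexanoyl-5,7-dihydroxy-2,2-dimethyl-2H-chromen-6-yl)methyl]-3,5-dihydroxy-4-methylcyclohexa-2,5-dien-1-one (CNP0319887.1), via o-quinone methide 31 (not isolated)
Conditions: 1,4-dioxane, 60 °C, N2
Reagents that add atoms: none
Why: Thermal loss of dimethylamine from the phenolic Mannich base should give the o-quinone methide, to which the trione adds through its only free nucleophilic ring carbon (Michael addition) to form the methylene bridge; the quaternary stereocentre is remote and cannot epimerise.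

**Compound list**
1 | 4,6-dibromobenzene-1,3-diol | Oc1cc(O)c(Br)cc1Br | starting material
2 | 3-bromoprop-1-ene (allyl bromide) | C=CCBr | starting material
3 | 1,5-dibromo-2,4-bis(prop-2-en-1-yloxy)benzene | C=CCOc1cc(OCC=C)c(Br)cc1Br | intermediate
4 | propan-2-one (acetone) | CC(C)=O | starting material
5 | [2,6-dibromo-3,5-bis(prop-2-en-1-yloxy)phenyl]lithium | [Li]c1c(Br)c(OCC=C)cc(OCC=C)c1Br | intermediate
6 | 2-[2,6-dibromo-3,5-bis(prop-2-en-1-yloxy)phenyl]propan-2-ol | CC(C)(O)c1c(Br)c(OCC=C)cc(OCC=C)c1Br | intermediate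
7 | N,N-dimethylformamide | CN(C)C=O | starting material
8 | lithium 2-[2-bromo-6-lithio-3,5-bis(prop-2-en-1-yloxy)phenyl]propan-2-olate | [Li]OC(C)(C)c1c([Li])c(OCC=C)cc(OCC=C)c1Br | intermediate
9 | 4-bromo-3,3-dimethyl-5,7-bis(prop-2-en-1-yloxy)-1,3-dihydro-2-benzofuran-1-ol (racemic lactol) | OC1OC(C)(C)c2c(Br)c(OCC=C)cc(OCC=C)c12 | intermediate
10 | methyltriphenylphosphonium bromide | C[P+](c1ccccc1)(c1ccccc1)c1ccccc1.[Br-] | starting material
11 | 3-bromo-2-(2-hydroxypropan-2-yl)-4,6-bis(prop-2-en-1-yloxy)benzaldehyde | CC(C)(O)c1c(Br)c(OCC=C)cc(OCC=C)c1C=O | intermediate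
12 | 2-[2-bromo-6-ethenyl-3,5-bis(prop-2-en-1-yloxy)phenyl]propan-2-ol | CC(C)(O)c1c(Br)c(OCC=C)cc(OCC=C)c1C=C | intermediate
13 | {2-[2-bromo-6-ethenyl-3,5-bis(prop-2-en-1-yloxy)phenyl]propan-2-yloxy}(phenyl)(pyridine)iodonium trifluoromethanesulfonate | CC(C)(O[I](c1ccccc1)[n+]1ccccc1)c1c(Br)c(OCC=C)cc(OCC=C)c1C=C.[O-]S(=O)(=O)C(F)(F)F | intermediate
14 | [2-bromo-6-ethenyl-3,5-bis(prop-2-en-1-yloxy)phenyl](propan-2-ylidene)oxonium trifluoromethanesulfonate | CC(C)=[O+]c1c(Br)c(OCC=C)cc(OCC=C)c1C=C.[O-]S(=O)(=O)C(F)(F)F | intermediate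
15 | 8-bromo-2,2-dimethyl-5,7-bis(prop-2-en-1-yloxy)-3,4-dihydro-2H-chromen-4-ylium trifluoromethanesulfonate | CC1(C)C[CH+]c2c(OCC=C)cc(OCC=C)c(Br)c2O1.[O-]S(=O)(=O)C(F)(F)F | intermediate
16 | 8-bromo-2,2-dimethyl-5,7-bis(prop-2-en-1-yloxy)-2H-chromene | CC1(C)C=Cc2c(OCC=C)cc(OCC=C)c(Br)c2O1 | intermediate
17 | N-methoxy-N-methylhexanamide | CCCCCC(=O)N(C)OC | starting material
18 | [2,2-dimethyl-5,7-bis(prop-2-en-1-yloxy)-2H-chromen-8-yl]lithium | CC1(C)C=Cc2c(OCC=C)cc(OCC=C)c([Li])c2O1 | intermediate
19 | 1-[2,2-dimethyl-5,7-bis(prop-2-en-1-yloxy)-2H-chromen-8-yl]hexan-1-one | CCCCCC(=O)c1c(OCC=C)cc(OCC=C)c2C=CC(C)(C)Oc12 | intermediate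
20 | 1-(5,7-dihydroxy-2,2-dimethyl-2H-chromen-8-yl)hexan-1-one | CCCCCC(=O)c1c(O)cc(O)c2C=CC(C)(C)Oc12 | intermediate
21 | N,N-dimethylmethyleneiminium iodide | C=[N+](C)C.[I-] | starting material
22 | 1-{6-[(dimethylamino)methyl]-5,7-dihydroxy-2,2-dimethyl-2H-chromen-8-yl}hexan-1-one | CCCCCC(=O)c1c(O)c(CN(C)C)c(O)c2C=CC(C)(C)Oc12 | intermediate
23 | dimethyl 2-methylpropanedioate | COC(=O)C(C)C(=O)OC | starting material
24 | (2E)-1-bromo-3,7-dimethylocta-2,6-diene (geranyl bromide) | BrC/C=C(\C)CCC=C(C)C | starting material
25 | dimethyl 2-[(2E)-3,7-dimethylocta-2,6-dien-1-yl]-2-methylpropanedioate | COC(=O)C(C)(C/C=C(\C)CCC=C(C)C)C(=O)OC | intermediate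
26 | (2R)-2-[(2E)-3,7-dimethylocta-2,6-dien-1-yl]-3-methoxy-2-methyl-3-oxopropanoic acid | OC(=O)[C@@](C)(C/C=C(\C)CCC=C(C)C)C(=O)OC | intermediate
27 | pentane-2,4-dione | CC(=O)CC(C)=O | starting material
28 | methyl (2R)-2-[(2E)-3,7-dimethylocta-2,6-dien-1-yl]-3-(1H-imidazol-1-yl)-2-methyl-3-oxopropanoate | O=C(n1ccnc1)[C@@](C)(C/C=C(\C)CCC=C(C)C)C(=O)OC | intermediate
29 | methyl (2R)-2-[(2E)-3,7-dimethylocta-2,6-dien-1-yl]-2-methyl-3,5,7-trioxooctanoate (enol mixture) | CC(=O)CC(=O)CC(=O)[C@@](C)(C/C=C(\C)CCC=C(C)C)C(=O)OC | intermediate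
30 | (4R)-2-acetyl-4-[(2E)-3,7-dimethylocta-2,6-dien-1-yl]-3,5-dihydroxy-4-methylcyclohexa-2,5-dien-1-one | O=C1C=C(O)[C@@](C)(C/C=C(\C)CCC=C(C)C)C(O)=C1C(C)=O | intermediate
31 | 8-hexanoyl-5-hydroxy-2,2-dimethyl-6-methylidene-2H-chromen-7(6H)-one (o-quinone methide) | C=C1C(=O)C(C(=O)CCCCC)=C2OC(C)(C)C=CC2=C1O | intermediate
32 | (4R)-2-acetyl-4-[(2E)-3,7-dimethylocta-2,6-dien-1-yl]-6-[(8-hexanoyl-5,7-dihydroxy-2,2-dimethyl-2H-chromen-6-yl)methyl]-3,5-dihydroxy-4-methylcyclohexa-2,5-dien-1-one (CNP0319887.1) | CCCCCC(=O)c1c(O)c(CC2=C(O)[C@@](C)(C/C=C(\C)CCC=C(C)C)C(O)=C(C(C)=O)C2=O)c(O)c2c1OC(C)(C)C=C2 | target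

Total steps: 12. Longest linear sequence: 9 steps (steps 1 to 8, then step 12).

**Steps most likely to fail**

1. Step 5 (proposed new method). The styrene or the electron-rich ring may attack iodine faster than the hindered alcohol exchanges onto it. The benzylic C–O bond may ionise, so that the vinyl group closes onto C2 from carbon before any aryl shift. The aryl shift itself may be slow, because the ring oxygens are meta to the migrating carbon. Fallback with known chemistry, from 3 back to 16: 3 would be metalated as in step 2 to aryllithium 5 and quenched with B(OMe)3 to give dimethyl [2,6-dibromo-3,5-bis(prop-2-en-1-yloxy)phenyl]boronate F1, which H2O2/NaOH would oxidise to 2,6-dibromo-3,5-bis(prop-2-en-1-yloxy)phenol F2. n-BuLi (2.1 equiv, −78 °C) would deprotonate the phenol and exchange one of the two equivalent bromines to give the C,O-dilithio species F3, and addition to 3-methylbut-2-enal would give 2-bromo-6-(1-hydroxy-3-methylbut-2-en-1-yl)-3,5-bis(prop-2-en-1-yloxy)phenol F4. Warming with pyridinium p-toluenesulfonate in toluene should dehydrate this to the (6Z)-o-quinone methide F5, whose oxa-6π electrocyclisation gives 16. Here the pyran oxygen comes from the phenol and the O1–C2 bond is made last.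

2. Step 10. The enzyme may discriminate poorly between the two enantiotopic ester groups, may prefer the other one, or may turn over the very lipophilic substrate slowly. Fallback, from 25 back to 26: half-saponification with KOH (1 equiv) in methanol would give the racemic half ester F6, and classical resolution by crystallisation with the appropriate 1-phenylethylamine enantiomer would give the diastereomerically pure ammonium salt F7 of the (R)-acid; acidification returns 26.

3. Step 12. The aminomethyl group may be lost or transferred by retro-Mannich exchange, the o-quinone methide may self-condense before the trione adds, and the amine set free may promote exchange of the methylene bridge. Fallback with the donor and acceptor roles exchanged, from 30 and 20 back to 32: 30 would be aminomethylated with N,N-dimethylmethyleneiminium iodide to the trione Mannich base F8, which on gentle warming should lose dimethylamine to give the 6-methylidene trione F9; the free C6 of phenol 20 would add to this Michael acceptor to give 32.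

**Further compounds**
F1 | step 5 | dimethyl [2,6-dibromo-3,5-bis(prop-2-en-1-yloxy)phenyl]boronate | COB(OC)c1c(Br)c(OCC=C)cc(OCC=C)c1Br
F2 | step 5 | 2,6-dibromo-3,5-bis(prop-2-en-1-yloxy)phenol | Oc1c(Br)c(OCC=C)cc(OCC=C)c1Br
F3 | step 5 | lithium 2-bromo-6-lithio-3,5-bis(prop-2-en-1-yloxy)phenolate | [Li]Oc1c([Li])c(OCC=C)cc(OCC=C)c1Br
F4 | step 5 | 2-bromo-6-(1-hydroxy-3-methylbut-2-en-1-yl)-3,5-bis(prop-2-en-1-yloxy)phenol (racemic) | CC(C)=CC(O)c1c(O)c(Br)c(OCC=C)cc1OCC=C
F5 | step 5 | (6Z)-2-bromo-6-(3-methylbut-2-en-1-ylidene)-3,5-bis(prop-2-en-1-yloxy)cyclohexa-2,4-dien-1-one | CC(C)=C/C=C1\C(=O)C(Br)=C(OCC=C)C=C1OCC=C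
F6 | step 10 | racemic 2-[(2E)-3,7-dimethylocta-2,6-dien-1-yl]-3-methoxy-2-methyl-3-oxopropanoic acid | OC(=O)C(C)(C/C=C(\C)CCC=C(C)C)C(=O)OC
F7 | step 10 | 1-phenylethanaminium (2R)-2-[(2E)-3,7-dimethylocta-2,6-dien-1-yl]-3-methoxy-2-methyl-3-oxopropanoate (one diastereomer; the SMILES omits the configuration of the amine) | [O-]C(=O)[C@@](C)(C/C=C(\C)CCC=C(C)C)C(=O)OC.CC([NH3+])c1ccccc1
F8 | step 12 | (4R)-2-acetyl-6-[(dimethylamino)methyl]-4-[(2E)-3,7-dimethylocta-2,6-dien-1-yl]-3,5-dihydroxy-4-methylcyclohexa-2,5-dien-1-one | CN(C)CC1=C(O)[C@@](C)(C/C=C(\C)CCC=C(C)C)C(O)=C(C(C)=O)C1=O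
F9 | step 12 | (6S)-4-acetyl-6-[(2E)-3,7-dimethylocta-2,6-dien-1-yl]-5-hydroxy-6-methyl-2-methylidenecyclohex-4-ene-1,3-dione | C=C1C(=O)[C@@](C)(C/C=C(\C)CCC=C(C)C)C(O)=C(C(C)=O)C1=O
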